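**Assumption:** atom labels C1–C15 are the germacrane positions of the target (ring carbons C1–C10, lactone carbons C11–C13 closed on O–C6, C14 = CHO on C10, C15 = CH2OH on C4); they are only a labelling aid. None of the stereochemical outcomes below has been tested experimentally; they are predictions from models and analogies.

## Retrosynthetic overview

1. Target 31 ⇐ silyl ether 30 ⇐ seco-triene 29 by ring-closing metathesis (C1=C10); the ten-membered ring B is closed last.
2. 29 ⇐ enal 25 + methanol + formaldehyde: the C9–OMe bond is the key disconnection (new oxa-Michael/α-methylenation that sets C9 and creates the C10 methylene handle).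
3. 25 ⇐ hydroxy enal 23: C8–O ester bond made with inversion (Mitsunobu); 23 ⇐ lactone 19 by diol unmasking and a two-carbon Wittig extension.
4. 19 (γ-lactone, ring A, formed first) ⇐ hydroxy acid 18: C6–O bond made with inversion (Mitsunobu lactonisation); 18 ⇐ indium allylation of dienal 9 (fragment 1) with bromide 15 (fragment 2).
5. 9 ⇐ but-2-yne-1,4-diol; 15 ⇐ (R)-solketal + methyl acrylate. The oxygen-bearing stereocentres C6, C8 and C9 are all fixed in C–O bond-forming steps.

## Route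

**Step 1**
Reactants: 1 but-2-yne-1,4-diol; 2 tert-butyl(chloro)diphenylsilane
Product: 3 4-[(tert-butyldiphenylsilyl)oxy]but-2-yn-1-ol
Conditions: imidazole, DMF, 0 °C to rt (3 equiv of 1)
Reagents that add atoms: tert-butyl(chloro)diphenylsilane, CC(C)(C)[Si](Cl)(c1ccccc1)c1ccccc1
Why: Statistical monosilylation (silyl ether formation) of the symmetric diol used in excess differentiates the two ends, the silylated end becoming C15 and the free end C6.

**Step 2**
Reactants: 3 4-[(tert-butyldiphenylsilyl)oxy]but-2-yn-1-ol; 4 iodine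
Product: 6 (2Z)-4-[(tert-butyldiphenylsilyl)oxy]-3-iodobut-2-en-1-ol, via vinylalanate 5 (not isolated)
Conditions: NaAlH2(OCH2CH2OMe)2, THF, 0 °C; then I2, −78 to 0 °C
Reagents that add atoms: iodine, I-I
Why: Hydroxyl-directed trans-hydroalumination of the propargylic alcohol puts aluminium on the distal alkyne carbon inside a five-membered alkoxyalanate, and iodinolysis with retention gives the Z-iodoalkene that fixes the C4=C5 geometry.

**Step 3**
Reactants: 6 (2Z)-4-[(tert-butyldiphenylsilyl)oxy]-3-iodobut-2-en-1-ol; 7 but-3-en-1-ylzinc bromide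
Product: 8 (2E)-3-{[(tert-butyldiphenylsilyl)oxy]methyl}hepta-2,6-dien-1-ol
Conditions: Pd(dppf)Cl2 (5 mol%), THF, 50 °C (3 equiv of 7)
Reagents that add atoms: but-3-en-1-ylzinc bromide, C=CCC[Zn]Br
Why: Negishi sp2–sp3 cross-coupling proceeds with retention at the alkenyl iodide, so the butenyl chain (C3–C1) is cis to the CH2OH carbon (C6), as the ring-cis C4=C5 alkene requires.

**Step 4**
Reactants: 8 (2E)-3-{[(tert-butyldiphenylsilyl)oxy]methyl}hepta-2,6-dien-1-ol
Product: 9 (2E)-3-{[(tert-butyldiphenylsilyl)oxy]methyl}hepta-2,6-dienal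
Conditions: MnO2, CH2Cl2, rt
Reagents that add atoms: none
Why: Allylic alcohol oxidation with MnO2 is chemoselective and neutral, so the trisubstituted alkene geometry is kept.

**Step 5**
Reactants: 10 [(4R)-2,2-dimethyl-1,3-dioxolan-4-yl]methanol ((R)-solketal)
Product: 11 (4S)-2,2-dimethyl-1,3-dioxolane-4-carbaldehyde
Conditions: (COCl)2, DMSO, CH2Cl2, −78 °C; then Et3N
Reagents that add atoms: none
Why: Swern oxidation gives the configurationally stable acetonide aldehyde without touching the stereocentre (the descriptor changes only through CIP priorities); it is used crude.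

**Step 6**
Reactants: 11 (4S)-2,2-dimethyl-1,3-dioxolane-4-carbaldehyde; 12 methyl acrylate
Product: 13 methyl 2-{[(4S)-2,2-dimethyl-1,3-dioxolan-4-yl](hydroxy)methyl}prop-2-enoate (both carbinol epimers)
Conditions: DABCO, 1,4-dioxane/H2O (1:1), rt, 3 d
Reagents that add atoms: methyl acrylate, C=CC(=O)OC
Why: Morita–Baylis–Hillman reaction joins C7 to C11; the new carbinol centre is irrelevant because step 7 turns it into an alkene carbon.

**Step 7**
Reactants: 13 methyl 2-{[(4S)-2,2-dimethyl-1,3-dioxolan-4-yl](hydroxy)methyl}prop-2-enoate; 14 N-bromosuccinimide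
Product: 15 methyl (2Z)-2-(bromomethyl)-3-[(4R)-2,2-dimethyl-1,3-dioxolan-4-yl]prop-2-enoate
Conditions: NBS, Me2S, CH2Cl2, 0 °C to rt
Reagents that add atoms: N-bromosuccinimide, BrN1C(=O)CCC1=O
Why: Corey–Kim-type activation of the allylic alcohol followed by SN2' attack of bromide gives the thermodynamically favoured Z-2-(bromomethyl)alkenoate under conditions that spare the acetonide.

**Step 8**
Reactants: 9 (2E)-3-{[(tert-butyldiphenylsilyl)oxy]methyl}hepta-2,6-dienal; 15 methyl (2Z)-2-(bromomethyl)-3-[(4R)-2,2-dimethyl-1,3-dioxolan-4-yl]prop-2-enoate; 16 lithium hydroxide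
Product: 18 (3S,4S,5E)-6-{[(tert-butyldiphenylsilyl)oxy]methyl}-3-[(4R)-2,2-dimethyl-1,3-dioxolan-4-yl]-4-hydroxy-2-methylidenedeca-5,9-dienoic acid, via hydroxy ester 17 (not isolated)
Conditions: indium powder, THF/H2O (1:1), rt; then LiOH, rt; then 1 M HCl to pH 4, 0 °C
Reagents that add atoms: lithium hydroxide, [Li+].[OH-]
Why: Barbier allylation through the Z-allylindium in a closed chair transition state should give the 6,7-syn alcohol, with the aldehyde entering anti to the dioxolane C–O bond of the H-eclipsed allylic conformer (non-chelated, by analogy with indium allylations of glyceraldehyde acetonide and alkylations of dioxolanyl enolates), which sets C7 as in the target and leaves C6 and C8 to be inverted later; hydroxide then cleaves the methyl ester (and any cis-lactone) to the seco acid.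

**Step 9**
Reactants: 18 (3S,4S,5E)-6-{[(tert-butyldiphenylsilyl)oxy]methyl}-3-[(4R)-2,2-dimethyl-1,3-dioxolan-4-yl]-4-hydroxy-2-methylidenedeca-5,9-dienoic acid
Product: 19 (4S,5R)-5-[(1E)-2-{[(tert-butyldiphenylsilyl)oxy]methyl}hexa-1,5-dien-1-yl]-4-[(4R)-2,2-dimethyl-1,3-dioxolan-4-yl]-3-methylideneoxolan-2-one (4,5-trans)
Conditions: PPh3, diisopropyl azodicarboxylate (DIAD), THF (0.01 M), 0 °C to rt
Reagents that add atoms: none
Why: Mitsunobu lactonisation activates the allylic C6 hydroxyl as its oxyphosphonium ion and the internal carboxylate displaces it (5-exo, SN2), so the C6–O bond forms with inversion and gives the 6,7-trans γ-lactone (ring A) of the target.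

**Step 10**
Reactants: 19 (4S,5R)-5-[(1E)-2-{[(tert-butyldiphenylsilyl)oxy]methyl}hexa-1,5-dien-1-yl]-4-[(4R)-2,2-dimethyl-1,3-dioxolan-4-yl]-3-methylideneoxolan-2-one
Product: 20 (4R,5R)-5-[(1E)-2-{[(tert-butyldiphenylsilyl)oxy]methyl}hexa-1,5-dien-1-yl]-4-[(1R)-1,2-dihydroxyethyl]-3-methylideneoxolan-2-one
Conditions: AcOH/H2O (4:1), 40 °C
Reagents that add atoms: none
Why: Mild acidic acetal hydrolysis frees the C8/C9 diol while the primary TBDPS ether and the lactone survive.

**Step 11**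
Reactants: 20 (4R,5R)-5-[(1E)-2-{[(tert-butyldiphenylsilyl)oxy]methyl}hexa-1,5-dien-1-yl]-4-[(1R)-1,2-dihydroxyethyl]-3-methylideneoxolan-2-one; 21 (triphenylphosphoranylidene)acetaldehyde
Product: 23 (2E,4S)-4-hydroxy-4-{(2R,3R)-2-[(1E)-2-{[(tert-butyldiphenylsilyl)oxy]methyl}hexa-1,5-dien-1-yl]-4-methylidene-5-oxooxolan-3-yl}but-2-enal, via hydroxy aldehyde 22 (not isolated)
Conditions: TEMPO (10 mol%), PhI(OAc)2, CH2Cl2, rt; then Ph3P=CHCHO, rt to 40 °C
Reagents that add atoms: (triphenylphosphoranylidene)acetaldehyde, O=CC=P(c1ccccc1)(c1ccccc1)c1ccccc1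
Why: TEMPO/PhI(OAc)2 oxidises the primary C9 alcohol in preference to the secondary C8 alcohol, and the sensitive α-hydroxy aldehyde is trapped at once by a stabilised Wittig ylide to give the E-enal (C9=C10–C14).

**Step 12**
Reactants: 23 (2E,4S)-4-hydroxy-4-{(2R,3R)-2-[(1E)-2-{[(tert-butyldiphenylsilyl)oxy]methyl}hexa-1,5-dien-1-yl]-4-methylidene-5-oxooxolan-3-yl}but-2-enal; 24 methacrylic acid
Product: 25 (1R,2E)-4-oxo-1-{(2R,3R)-2-[(1E)-2-{[(tert-butyldiphenylsilyl)oxy]methyl}hexa-1,5-dien-1-yl]-4-methylidene-5-oxooxolan-3-yl}but-2-en-1-yl 2-methylprop-2-enoate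
Conditions: PPh3, DIAD, toluene, −20 °C to rt
Reagents that add atoms: methacrylic acid, CC(=C)C(=O)O
Why: Mitsunobu esterification displaces the activated allylic C8 oxyphosphonium by methacrylate with SN2 inversion, which brings C8 to the configuration of the target and installs the ester before the C14 aldehyde can form a lactol with a free C8 hydroxyl.

**Step 13**
Reactants: 25 (1R,2E)-4-oxo-1-{(2R,3R)-2-[(1E)-2-{[(tert-butyldiphenylsilyl)oxy]methyl}hexa-1,5-dien-1-yl]-4-methylidene-5-oxooxolan-3-yl}but-2-en-1-yl 2-methylprop-2-enoate; 26 methanol; 27 formaldehyde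
Product: 29 (1S,2S)-2-methoxy-3-methylidene-4-oxo-1-{(2R,3S)-2-[(1E)-2-{[(tert-butyldiphenylsilyl)oxy]methyl}hexa-1,5-dien-1-yl]-4-methylidene-5-oxooxolan-3-yl}butyl 2-methylprop-2-enoate, via methoxy aldehyde 28 (not isolated)
Conditions: (S)-2-{bis[3,5-bis(trifluoromethyl)phenyl][(trimethylsilyl)oxy]methyl}pyrrolidine (20 mol%), PhCO2H (20 mol%), 37% aq. CH2O (3 equiv), MeOH, rt
Reagents that add atoms: methanol, CO; formaldehyde, C=O
Why: Proposed new method: a three-component amine-catalysed oxa-Michael/α-methylenation in which the enal forms an E-iminium ion with the diarylprolinol silyl ether, methanol (solvent) adds reversibly to C9 on the face away from the CAr2(OSiMe3) group (the steric model predicts 9S with the S catalyst, i.e. the 8,9-syn ether), and the resulting enamine is trapped by formaldehyde and loses water, which makes the otherwise unfavourable methanol addition irreversible because the α-branched acrolein has no α-hydrogen for retro-addition and is a poor iminium substrate; the closest known reactions are the amine-catalysed oxa-Michael/aldol-condensation domino of salicylaldehydes with enals (2H-chromenes), iminium-catalysed β-oxygenation of enals with oximes, and amine-catalysed α-hydroxymethylation/α-methylenation of aldehydes with aqueous formaldehyde.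

**Step 14**
Reactants: 29 (1S,2S)-2-methoxy-3-methylidene-4-oxo-1-{(2R,3S)-2-[(1E)-2-{[(tert-butyldiphenylsilyl)oxy]methyl}hexa-1,5-dien-1-yl]-4-methylidene-5-oxooxolan-3-yl}butyl 2-methylprop-2-enoate
Product: 30 15-O-(tert-butyldiphenylsilyl) ether of the target, (1(10)E,4E,6R,7S,8S,9S)-15-[(tert-butyldiphenylsilyl)oxy]-9-methoxy-14-oxogermacra-1(10),4,11(13)-trien-12,6-olid-8-yl 2-methylprop-2-enoate
Conditions: second-generation Hoveyda–Grubbs catalyst RuCl2(=CH-C6H4-2-OiPr)(H2IMes) (10 mol%), 1,4-benzoquinone (20 mol%), toluene (1 mM), 80 °C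
Reagents that add atoms: none
Why: Ring-closing metathesis between the terminal vinyl group (C1) and the 2-substituted acrolein (C10) releases ethene and closes ring B, and the ten-membered ring should favour the ring-cis trisubstituted alkene (C2 cis to C9, CHO trans to C2), which is also the thermodynamically preferred enal geometry.

**Step 15**
Reactants: 30 15-O-(tert-butyldiphenylsilyl) ether of the target
Product: 31 (1(10)E,4E,6R,7S,8S,9S)-15-hydroxy-9-methoxy-14-oxogermacra-1(10),4,11(13)-trien-12,6-olid-8-yl 2-methylprop-2-enoate (CNP0114830.1)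
Conditions: HF·pyridine, THF/pyridine, 0 °C to rt
Reagents that add atoms: none
Why: Buffered fluoride desilylation removes the primary allylic TBDPS ether without touching the enal, the methacrylate or the α-methylene lactone.

## Compound list

1 | but-2-yne-1,4-diol | OCC#CCO | starting material
2 | tert-butyl(chloro)diphenylsilane | CC(C)(C)[Si](Cl)(c1ccccc1)c1ccccc1 | starting material
3 | 4-[(tert-butyldiphenylsilyl)oxy]but-2-yn-1-ol | OCC#CCO[Si](c1ccccc1)(c1ccccc1)C(C)(C)C | intermediate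
4 | iodine | I-I | starting material
5 | sodium 3-{[(tert-butyldiphenylsilyl)oxy]methyl}-2,2-bis(2-methoxyethoxy)-2,5-dihydro-1,2-oxaluminol-2-uide (cyclic vinylalanate) | [Na+].COCCO[Al-]1(OCCOC)OCC=C1CO[Si](c1ccccc1)(c1ccccc1)C(C)(C)C | intermediate
6 | (2Z)-4-[(tert-butyldiphenylsilyl)oxy]-3-iodobut-2-en-1-ol | OC/C=C(\I)CO[Si](c1ccccc1)(c1ccccc1)C(C)(C)C | intermediate
7 | but-3-en-1-ylzinc bromide | C=CCC[Zn]Br | starting material
8 | (2E)-3-{[(tert-butyldiphenylsilyl)oxy]methyl}hepta-2,6-dien-1-ol (CH2OH cis to the butenyl chain) | OC/C=C(\CCC=C)CO[Si](c1ccccc1)(c1ccccc1)C(C)(C)C | intermediate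
9 | (2E)-3-{[(tert-butyldiphenylsilyl)oxy]methyl}hepta-2,6-dienal | O=C/C=C(\CCC=C)CO[Si](c1ccccc1)(c1ccccc1)C(C)(C)C | intermediate
10 | [(4R)-2,2-dimethyl-1,3-dioxolan-4-yl]methanol ((R)-solketal) | OC[C@@H]1COC(C)(C)O1 | starting material
11 | (4S)-2,2-dimethyl-1,3-dioxolane-4-carbaldehyde | O=C[C@@H]1COC(C)(C)O1 | intermediate
12 | methyl acrylate | C=CC(=O)OC | starting material
13 | methyl 2-{[(4S)-2,2-dimethyl-1,3-dioxolan-4-yl](hydroxy)methyl}prop-2-enoate (carbinol epimers) | COC(=O)C(=C)C(O)[C@@H]1COC(C)(C)O1 | intermediate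
14 | N-bromosuccinimide | BrN1C(=O)CCC1=O | starting material
15 | methyl (2Z)-2-(bromomethyl)-3-[(4R)-2,2-dimethyl-1,3-dioxolan-4-yl]prop-2-enoate | COC(=O)/C(CBr)=C/[C@@H]1COC(C)(C)O1 | intermediate
16 | lithium hydroxide | [Li+].[OH-] | starting material
17 | methyl (3S,4S,5E)-6-{[(tert-butyldiphenylsilyl)oxy]methyl}-3-[(4R)-2,2-dimethyl-1,3-dioxolan-4-yl]-4-hydroxy-2-methylidenedeca-5,9-dienoate | COC(=O)C(=C)[C@@H]([C@@H](O)/C=C(\CCC=C)CO[Si](c1ccccc1)(c1ccccc1)C(C)(C)C)[C@@H]1COC(C)(C)O1 | intermediate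
18 | (3S,4S,5E)-6-{[(tert-butyldiphenylsilyl)oxy]methyl}-3-[(4R)-2,2-dimethyl-1,3-dioxolan-4-yl]-4-hydroxy-2-methylidenedeca-5,9-dienoic acid | OC(=O)C(=C)[C@@H]([C@@H](O)/C=C(\CCC=C)CO[Si](c1ccccc1)(c1ccccc1)C(C)(C)C)[C@@H]1COC(C)(C)O1 | intermediate
19 | (4S,5R)-5-[(1E)-2-{[(tert-butyldiphenylsilyl)oxy]methyl}hexa-1,5-dien-1-yl]-4-[(4R)-2,2-dimethyl-1,3-dioxolan-4-yl]-3-methylideneoxolan-2-one | C=C1C(=O)O[C@H](/C=C(\CCC=C)CO[Si](c2ccccc2)(c2ccccc2)C(C)(C)C)[C@H]1[C@@H]3COC(C)(C)O3 | intermediate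
20 | (4R,5R)-5-[(1E)-2-{[(tert-butyldiphenylsilyl)oxy]methyl}hexa-1,5-dien-1-yl]-4-[(1R)-1,2-dihydroxyethyl]-3-methylideneoxolan-2-one | C=C1C(=O)O[C@H](/C=C(\CCC=C)CO[Si](c2ccccc2)(c2ccccc2)C(C)(C)C)[C@H]1[C@@H](O)CO | intermediate
21 | (triphenylphosphoranylidene)acetaldehyde | O=CC=P(c1ccccc1)(c1ccccc1)c1ccccc1 | starting material
22 | (2R)-2-hydroxy-2-{(2R,3R)-2-[(1E)-2-{[(tert-butyldiphenylsilyl)oxy]methyl}hexa-1,5-dien-1-yl]-4-methylidene-5-oxooxolan-3-yl}acetaldehyde | C=C1C(=O)O[C@H](/C=C(\CCC=C)CO[Si](c2ccccc2)(c2ccccc2)C(C)(C)C)[C@H]1[C@@H](O)C=O | intermediate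
23 | (2E,4S)-4-hydroxy-4-{(2R,3R)-2-[(1E)-2-{[(tert-butyldiphenylsilyl)oxy]methyl}hexa-1,5-dien-1-yl]-4-methylidene-5-oxooxolan-3-yl}but-2-enal (C8 epimeric to the target) | C=C1C(=O)O[C@H](/C=C(\CCC=C)CO[Si](c2ccccc2)(c2ccccc2)C(C)(C)C)[C@H]1[C@@H](O)/C=C/C=O | intermediate
24 | methacrylic acid | CC(=C)C(=O)O | starting material
25 | (1R,2E)-4-oxo-1-{(2R,3R)-2-[(1E)-2-{[(tert-butyldiphenylsilyl)oxy]methyl}hexa-1,5-dien-1-yl]-4-methylidene-5-oxooxolan-3-yl}but-2-en-1-yl 2-methylprop-2-enoate | C=C1C(=O)O[C@H](/C=C(\CCC=C)CO[Si](c2ccccc2)(c2ccccc2)C(C)(C)C)[C@H]1[C@H](OC(=O)C(C)=C)/C=C/C=O | intermediate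
26 | methanol | CO | starting material
27 | formaldehyde | C=O | starting material
28 | (1S,2S)-2-methoxy-4-oxo-1-{(2R,3S)-2-[(1E)-2-{[(tert-butyldiphenylsilyl)oxy]methyl}hexa-1,5-dien-1-yl]-4-methylidene-5-oxooxolan-3-yl}butyl 2-methylprop-2-enoate (present largely as its enamine with the catalyst) | C=C1C(=O)O[C@H](/C=C(\CCC=C)CO[Si](c2ccccc2)(c2ccccc2)C(C)(C)C)[C@H]1[C@H](OC(=O)C(C)=C)[C@@H](OC)CC=O | intermediate
29 | (1S,2S)-2-methoxy-3-methylidene-4-oxo-1-{(2R,3S)-2-[(1E)-2-{[(tert-butyldiphenylsilyl)oxy]methyl}hexa-1,5-dien-1-yl]-4-methylidene-5-oxooxolan-3-yl}butyl 2-methylprop-2-enoate | C=C1C(=O)O[C@H](/C=C(\CCC=C)CO[Si](c2ccccc2)(c2ccccc2)C(C)(C)C)[C@H]1[C@H](OC(=O)C(C)=C)[C@@H](OC)C(=C)C=O | intermediate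
30 | (1(10)E,4E,6R,7S,8S,9S)-15-[(tert-butyldiphenylsilyl)oxy]-9-methoxy-14-oxogermacra-1(10),4,11(13)-trien-12,6-olid-8-yl 2-methylprop-2-enoate | C=C(C)C(=O)O[C@H]1[C@H]2C(=C)C(=O)O[C@@H]2/C=C(/CO[Si](c3ccccc3)(c3ccccc3)C(C)(C)C)CC/C=C(/C=O)[C@@H]1OC | intermediate
31 | (1(10)E,4E,6R,7S,8S,9S)-15-hydroxy-9-methoxy-14-oxogermacra-1(10),4,11(13)-trien-12,6-olid-8-yl 2-methylprop-2-enoate (both ring alkenes ring-cis) | C=C(C)C(=O)O[C@H]1[C@H]2C(=C)C(=O)O[C@@H]2/C=C(/CO)CC/C=C(/C=O)[C@@H]1OC | target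

## Step count and risks

Total steps: 15. Longest linear sequence: 12 (steps 1–4, then 8–15).

**Step 13 (the proposed new reaction).** Methanol addition is reversible, so the C9 selectivity depends on how the two diastereomeric enamines are trapped, and the C8 ester may oppose the catalyst. γ-Deprotonation (dienamine) could also erode C8. The fallback uses known chemistry; it sets out from diol 20 and comes back at 29. Diol 20 is oxidised to hydroxy aldehyde 22 as in step 11 (TEMPO, PhI(OAc)2) and, without the Wittig reaction, is converted with HC(OMe)3 and pyridinium tosylate in MeOH into the hydroxy dimethyl acetal F1. Mitsunobu esterification of F1 with methacrylic acid 24 (PPh3, DIAD) inverts C8 and gives the acyloxy acetal F2. F2 is coupled with commercial acrolein under sulfide-mediated Baylis–Hillman conditions for acetals (Me2S, TMSOTf, CH2Cl2, −78 to −20 °C). This gives the β-sulfonium aldehyde triflate F3 in the flask, and DBU eliminates Me2S to give 29. Here C9 is set in the C–C bond-forming step: participation of the C8 ester in the oxocarbenium ion (dioxolanylium ion, opened with inversion) should lead to the 8,9-syn ether, and any minor C9 epimer is removed by chromatography.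

**Step 14 (ring-closing metathesis).** The ten-membered ring is strained, the acrolein olefin is electron-poor, and the methacrylate and the lactone methylene are competing 1,1-disubstituted partners. The fallback sets out from 29 and comes back at 30; it takes the aldehyde out of the ring-closing event so that the C10 olefin becomes the most electron-rich of the three. Luche reduction of 29 (NaBH4, CeCl3·7H2O, MeOH, −78 °C) gives the 2-substituted allylic alcohol F4. Hydroxyl-assisted ring closure of F4 with the second-generation Grubbs catalyst RuCl2(=CHPh)(H2IMes)(PCy3) (CH2Cl2, 40 °C, 1 mM) gives the macrocyclic allylic alcohol F5. MnO2 (CH2Cl2, rt) then oxidises only the allylic C14 alcohol to give 30.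

**Step 8 (indium allylation).** Both the syn sense and the facial selectivity relative to the dioxolane are inferred from analogy, and the aqueous indium transition state is loose. The fallback sets out from bromide 15 (with dienal 9) and comes back at acid 18; it replaces the Barbier reaction by a stereospecific type-one allylboration through a tight six-membered boron transition state. Borylation of 15 (B2pin2, Pd2(dba)3, toluene, 50 °C) gives the allylboronate F6. F6 adds to 9 (toluene, 80 °C, or Sc(OTf)3 10 mol%, CH2Cl2, −78 °C) to give hydroxy ester 17, and the LiOH treatment of step 8 (which also opens any cis-lactone) returns 18.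

## Further compounds

F1 | step 13 | (4R,5R)-5-[(1E)-2-{[(tert-butyldiphenylsilyl)oxy]methyl}hexa-1,5-dien-1-yl]-4-[(1R)-1-hydroxy-2,2-dimethoxyethyl]-3-methylideneoxolan-2-one | C=C1C(=O)O[C@H](/C=C(\CCC=C)CO[Si](c2ccccc2)(c2ccccc2)C(C)(C)C)[C@H]1[C@@H](O)C(OC)OC
F2 | step 13 | (1S)-2,2-dimethoxy-1-{(2R,3S)-2-[(1E)-2-{[(tert-butyldiphenylsilyl)oxy]methyl}hexa-1,5-dien-1-yl]-4-methylidene-5-oxooxolan-3-yl}ethyl 2-methylprop-2-enoate | C=C1C(=O)O[C@H](/C=C(\CCC=C)CO[Si](c2ccccc2)(c2ccccc2)C(C)(C)C)[C@H]1[C@H](OC(=O)C(C)=C)C(OC)OC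
F3 | step 13 | {(3S,4S)-2-formyl-3-methoxy-4-[(2-methylprop-2-enoyl)oxy]-4-{(2R,3S)-2-[(1E)-2-{[(tert-butyldiphenylsilyl)oxy]methyl}hexa-1,5-dien-1-yl]-4-methylidene-5-oxooxolan-3-yl}butyl}dimethylsulfonium triflate (C10 epimers, not isolated) | C=C1C(=O)O[C@H](/C=C(\CCC=C)CO[Si](c2ccccc2)(c2ccccc2)C(C)(C)C)[C@H]1[C@H](OC(=O)C(C)=C)[C@@H](OC)C(C=O)C[S+](C)C.[O-]S(=O)(=O)C(F)(F)F
F4 | step 14 | (1S,2S)-3-(hydroxymethyl)-2-methoxy-1-{(2R,3S)-2-[(1E)-2-{[(tert-butyldiphenylsilyl)oxy]methyl}hexa-1,5-dien-1-yl]-4-methylidene-5-oxooxolan-3-yl}but-3-en-1-yl 2-methylprop-2-enoate | C=C1C(=O)O[C@H](/C=C(\CCC=C)CO[Si](c2ccccc2)(c2ccccc2)C(C)(C)C)[C@H]1[C@H](OC(=O)C(C)=C)[C@@H](OC)C(=C)CO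
F5 | step 14 | (1(10)Z,4E,6R,7S,8S,9S)-15-[(tert-butyldiphenylsilyl)oxy]-14-hydroxy-9-methoxygermacra-1(10),4,11(13)-trien-12,6-olid-8-yl 2-methylprop-2-enoate | C=C(C)C(=O)O[C@H]1[C@H]2C(=C)C(=O)O[C@@H]2/C=C(/CO[Si](c3ccccc3)(c3ccccc3)C(C)(C)C)CC/C=C(/CO)[C@@H]1OC
F6 | step 8 | methyl (2E)-3-[(4R)-2,2-dimethyl-1,3-dioxolan-4-yl]-2-[(4,4,5,5-tetramethyl-1,3,2-dioxaborolan-2-yl)methyl]prop-2-enoate (dioxolanyl cis to CH2B) | COC(=O)/C(CB1OC(C)(C)C(C)(C)O1)=C/[C@@H]2COC(C)(C)O2
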